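The earlier runs and the new flask were computed with made-up constants.

1. The constants are hidden, so we keep a ledger of incoming ligand, in fractions of its charge; it is the limiting reagent once leaving ligand has taken its part, because what then stays is less than the starting complex charged.

common to all: starting complex 0.050 M (fed, over 4.0 h)

|  | incoming ligand | leaving ligand | remark | time |
|---|---|---|---|---|
| south-east | 0.055 M | 0.050 M | run made earlier |  |
| flask | 0.0550 M | 0.0250 M |  | 8.0 h |

south-east run (percent of the starting complex charged)

| time / min | starting complex / % | complex with three exchanged / % |
|---|---|---|
| 10.0 | 4.1 | 0.2 |
| 20.0 | 8.2 | 0 |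
| 30.0 | 12.5 | 0 |
| 40.0 | 16.8 | 0 |
| 50.0 | 20.6 | 0 |

(each reading ± 0.3 percentage points)

- leaving ligand is meant together with its idle adduct
- the numbers in the tables scatter by 0.3 percentage points (one standard deviation)
- reactions considered so far: starting complex + incoming ligand <-> leaving ligand + complex with one exchanged; complex with one exchanged + incoming ligand <-> leaving ligand + complex with two exchanged; complex with two exchanged + incoming ligand <-> leaving ligand + complex with three exchanged; complex with three exchanged + incoming ligand <-> leaving ligand + complex with four exchanged; leaving ligand + incoming ligand <-> idle adduct
- percentages count the whole charge, also what has not yet gone in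
- the earlier runs do not show how much of incoming ligand is bound; that part of a forecast is a guess
- no earlier run changes the charge of leaving ligand; that part of a forecast is a guess

* part of the starting complex that has reacted at 8.0 h
* share of the unused incoming ligand that is free and not bound as idle adduct, at 8.0 h

2. In the south-east run 20.8% had been fed at 50.0 min and 20.6% was found, a gap within the scatter of 0.3 percentage points.

3. Our guess is tight binding: each leaving ligand ties up one incoming ligand as idle adduct. The spare share, the part of the incoming charge not tied up at the start, is then 54.5% in the flask, against 9.09% in the south-east run.

4. Each exchange debits the spare share twice: one incoming ligand is consumed, and the leaving ligand released ties up another. On that guess the books close near 30.0% of the starting complex, counted in single exchanges.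

5. The forward rate of the first exchange goes with the free incoming ligand, which each debit lowers, so we commit to half that ceiling: 15.0% reacted, which makes the free part 31.6% of the unused incoming ligand.

6. The forecast gave 10% reacted (1% to 35%) and 80% free (35% to 99%): “The bound fraction of incoming ligand is unconstrained by the data.”

7. The flask gives 16.9% reacted and 27.6% free.

    starting complex + incoming ligand ⇌ leaving ligand + complex with one exchanged (K = 0.427, k = 4.33 × 10⁻⁴ M⁻¹ s⁻¹)
    complex with one exchanged + incoming ligand ⇌ leaving ligand + complex with two exchanged (K = 0.150, k = 2.07 × 10⁻⁴ M⁻¹ s⁻¹)
    complex with two exchanged + incoming ligand ⇌ leaving ligand + complex with three exchanged (K = 0.291, k = 3.56 × 10⁻⁴ M⁻¹ s⁻¹)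
    complex with three exchanged + incoming ligand ⇌ leaving ligand + complex with four exchanged (K = 0.194, k = 6.47 × 10⁻⁴ M⁻¹ s⁻¹)
    leaving ligand + incoming ligand ⇌ idle adduct, settled at all times (K = 5100 M⁻¹)

In the flask, the spare share less two debits per exchange, every exchanged complex counted, leaves 22.3% of the charge, and 23.2% of incoming ligand stands free. As that share fell, the half-life of starting complex by the forward rate of the first exchange alone stretched from 21 h at 4.25 h to 35 h at 8.00 h, long against the 8.0 h of the flask. In the neighbour flask with 0.015 M of leaving ligand, the spare share is 72.7% and the same debits leave 30.3%, where 30.9% of incoming ligand stands free.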